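Ring B of ferugin (C1, C5–C10) carries oxygen at C6 and C9 on either side of C7, and C14 on C8: the pattern of a cyclohepta-1,4-diene with enol ethers at C5=C6 and C8=C9. It is therefore disconnected at C7–C8 and C10–C1 into a ring A 2-siloxydiene and a siloxyvinyl diazoacetate. One rhodium-carbenoid cyclopropanation/Cope sequence joins the fragments, closes ring B, sets the quaternary C1 and delivers both oxygens masked and differentiated, with C14 in place as an ester. The precursor is the kinetic triethylsilyl enol ether of a 1-acetyl-2-methylcyclopentene that bears the C4 carbinol, made from (S)-terpinen-4-ol.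

Key step: step 9

Remark: daucane numbering is used throughout (ring A = C1–C5, ring B = C1, C5–C10); α is the face of H5 and of the C6 and C9 oxygens, β the face of the C1 methyl and the C4 hydroxyl.

Remark: the three silyl groups are graded in lability (C4–OSiMe3, C6 enol OSiEt3, C9 enol OSi(tBu)Me2) so that, after the key step, C6 and C4 can be unmasked together while C9 stays masked.

Remark: (S)-terpinen-4-ol is assumed to be available in high enantiomeric purity, and Rh2(S-PTAD)4, dirhodium tetrakis[(S)-(1-adamantyl)(N-phthalimido)acetate], is assumed to be the catalyst enantiomer that leads to cyclopropane 12; should its sense be the reverse on this diene, Rh2(R-PTAD)4 takes its place.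

Step 1
Reactants: 1 (S)-terpinen-4-ol
Product: 2 trimethyl{[(1S)-4-methyl-1-(propan-2-yl)cyclohex-3-en-1-yl]oxy}silane
Conditions: Me3SiCl, imidazole, DMF, rt
Reagents that add atoms: chlorotrimethylsilane, C[Si](C)(C)Cl
Why: Imidazole-promoted O-silylation puts the small trimethylsilyl group on the tertiary alcohol, which masks it for the carbonyl and carbenoid chemistry ahead and can later be removed by the same mild acid that unmasks C6, the stereocentre being untouched.

Step 2
Reactants: 2 trimethyl{[(1S)-4-methyl-1-(propan-2-yl)cyclohex-3-en-1-yl]oxy}silane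
Product: 3 (3S)-6-oxo-3-(propan-2-yl)-3-(trimethylsilyloxy)heptanal
Conditions: O3, CH2Cl2, −78 °C; then PPh3, −78 °C → rt
Reagents that add atoms: ozone, [O-][O+]=O
Why: Ozonolysis of the only alkene with aprotic reductive work-up cleaves the ring to the keto aldehyde without disturbing the silyl ether or the quaternary stereocentre.

Step 3
Reactants: 3 (3S)-6-oxo-3-(propan-2-yl)-3-(trimethylsilyloxy)heptanal
Product: 4 (5R)-2-methyl-5-(propan-2-yl)-5-(trimethylsilyloxy)cyclopent-1-ene-1-carbaldehyde
Conditions: piperidine (cat.), AcOH (cat.), toluene, 4 Å MS, 70 °C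
Reagents that add atoms: none
Why: Amine-catalysed intramolecular aldol condensation, in which the aldehyde forms its enamine faster than the ketone, the enamine carbon closes onto the methyl ketone (5-exo-trig) and dehydration gives the tetrasubstituted cyclopentenecarbaldehyde, the mode known for the analogous keto aldehyde from limonene, with the carbinol stereocentre unaffected.

Step 4
Reactants: 4 (5R)-2-methyl-5-(propan-2-yl)-5-(trimethylsilyloxy)cyclopent-1-ene-1-carbaldehyde; 5 methylmagnesium bromide
Product: 6 1-[(5R)-2-methyl-5-(propan-2-yl)-5-(trimethylsilyloxy)cyclopent-1-en-1-yl]ethan-1-ol (both carbinol epimers)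
Conditions: MeMgBr, THF, −78 → 0 °C; aq. NH4Cl
Reagents that add atoms: none
Why: Grignard 1,2-addition to the enal gives the secondary allylic alcohol, whose new carbinol centre needs no control because it is oxidised in the next step.

Step 5
Reactants: 6 1-[(5R)-2-methyl-5-(propan-2-yl)-5-(trimethylsilyloxy)cyclopent-1-en-1-yl]ethan-1-ol
Product: 7 1-[(5R)-2-methyl-5-(propan-2-yl)-5-(trimethylsilyloxy)cyclopent-1-en-1-yl]ethan-1-one
Conditions: Dess–Martin periodinane, pyridine, CH2Cl2, 0 °C → rt
Reagents that add atoms: none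
Why: Dess–Martin oxidation under buffered conditions converts the allylic alcohol into the methyl ketone without ionising the acid-sensitive tertiary allylic silyl ether.

Step 6
Reactants: 7 1-[(5R)-2-methyl-5-(propan-2-yl)-5-(trimethylsilyloxy)cyclopent-1-en-1-yl]ethan-1-one
Product: 8 fragment 1, triethyl({1-[(5R)-2-methyl-5-(propan-2-yl)-5-(trimethylsilyloxy)cyclopent-1-en-1-yl]ethenyl}oxy)silane
Conditions: LiN(iPr)2, THF, −78 °C; then Et3SiCl, −78 → 0 °C
Reagents that add atoms: chlorotriethylsilane, CC[Si](Cl)(CC)CC
Why: Kinetic deprotonation of the enone at the acetyl methyl group (the α′ position) and O-silylation give the cross-conjugated 2-siloxydiene, whose triethylsilyl enol ether can be purified yet is far more acid-labile than the tert-butyldimethylsilyl enol ether that fragment 2 brings.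

Step 7
Reactants: 9 methyl acetoacetate
Product: 10 methyl 2-diazo-3-oxobutanoate
Conditions: 4-AcNHC6H4SO2N3, Et3N, MeCN, 0 °C → rt
Reagents that add atoms: 4-acetamidobenzenesulfonyl azide, CC(=O)Nc1ccc(cc1)S(=O)(=O)N=[N+]=[N-]
Why: Regitz diazo transfer to the active methylene group of the β-keto ester gives the diazoacetoacetate.

Step 8
Reactants: 10 methyl 2-diazo-3-oxobutanoate
Product: 11 fragment 2, methyl 3-(tert-butyldimethylsilyloxy)-2-diazobut-3-enoate
Conditions: tBuMe2SiOTf, Et3N, CH2Cl2, 0 °C
Reagents that add atoms: tert-butyldimethylsilyl triflate, CC(C)(C)[Si](C)(C)OS(=O)(=O)C(F)(F)F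
Why: Enol silyl ether formation at the acetyl group with the silyl triflate and triethylamine gives the siloxyvinyl diazoacetate, a known type of carbenoid precursor.

Step 9
Reactants: 8 fragment 1; 11 fragment 2
Product: 13 methyl (1R,4R)-9-(tert-butyldimethylsilyloxy)-6-(triethylsilyloxy)-4-(trimethylsilyloxy)dauca-5,8-dien-14-oate, via cis-divinylcyclopropane 12 (not isolated)
Conditions: Rh2(S-PTAD)4 (1 mol %), 11 (1.5 equiv) added slowly, hexanes, 0 °C → rt; then toluene, 110 °C
Reagents that add atoms: none
Why: Rh2(S-PTAD)4 turns 11 into a donor/acceptor siloxyvinylcarbenoid that cyclopropanates the exposed, electron-rich CH2=C(OSiEt3) unit of 8 (bonds C8–C7 and C8–C6) and leaves the shielded tetrasubstituted ring alkene alone, which is the site selectivity the step needs. The closest known reaction type is the tandem cyclopropanation/Cope rearrangement of vinyldiazoacetates with dienes (formal [4+3] cycloaddition), which is known for oxygen-substituted dienes and for diene termini that become quaternary. In 12 the cyclopentenyl group is expected to sit cis to the siloxyvinyl group, as donor/acceptor carbenoids place the unsaturated alkene substituent next to the donor, and the two vinyl groups then undergo a concerted [3,3] shift through the boat transition state, breaking C6–C8 and forming C10–C1. Ring B is thus closed in a pericyclic, strain-releasing mode as a cyclohepta-1,4-diene whose C5=C6 and C8=C9 bonds are the two enol ethers. C1 is the only new stereocentre that remains; it follows stereospecifically from the (1S,2R) configuration of the cyclopropane, which brings C10 to the ring A face cis to the isopropyl group, and that configuration is imposed by the chiral catalyst on an alkene two bonds away from C4. Because the C1 methyl is the inward-pointing substituent of the boat, the shift is planned at about 110 °C with 8 as the limiting partner so that no free diene is left to isomerise, and the donor/acceptor substitution of the breaking C6–C8 bond should lower the barrier.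

Step 10
Reactants: 13 methyl (1R,4R)-9-(tert-butyldimethylsilyloxy)-6-(triethylsilyloxy)-4-(trimethylsilyloxy)dauca-5,8-dien-14-oate
Product: 14 methyl (1R,4R,5R)-9-(tert-butyldimethylsilyloxy)-4-hydroxy-6-oxodauc-8-en-14-oate (trans-fused, H5 α)
Conditions: 0.5 M aq. HCl, THF, 0 °C → rt
Reagents that add atoms: none
Why: Acid hydrolysis of silyl ethers, in which the electron-rich C5=C6 triethylsilyl enol ether is protonated at C5 and the tertiary trimethylsilyl ether is cleaved while the tert-butyldimethylsilyl enol ether of the β-keto ester (a vinylogous carbonate, much less basic at carbon) should survive; C5, epimerisable next to the new ketone, is expected to settle as the trans-fused isomer, in which C6 avoids the cis isopropyl group and the C4 hydroxyl hydrogen-bonds to the C6 carbonyl.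

Step 11
Reactants: 14 methyl (1R,4R,5R)-9-(tert-butyldimethylsilyloxy)-4-hydroxy-6-oxodauc-8-en-14-oate
Product: 15 methyl (1R,4R,5S,6S)-9-(tert-butyldimethylsilyloxy)-4,6-dihydroxydauc-8-en-14-oate (6α-OH)
Conditions: Me4NBH(OAc)3, AcOH/MeCN (1:1), −30 → −20 °C
Reagents that add atoms: none
Why: Hydroxyl-directed Evans–Saksena reduction, in which the C4 hydroxyl exchanges onto boron and the alkoxyborohydride delivers hydride intramolecularly to the β-face of the C6 carbonyl, the face on which O4 lies, so that the new hydroxyl is 6α (anti to O4, cis to H5) while the enoate is inert to this mild reagent.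

Step 12
Reactants: 15 methyl (1R,4R,5S,6S)-9-(tert-butyldimethylsilyloxy)-4,6-dihydroxydauc-8-en-14-oate
Product: 17 (1R,4R,5S,6S)-4,6-dihydroxydauc-8(14)-en-9-one, via allylic alcohol 16 (not isolated)
Conditions: iBu2AlH (6 equiv), CH2Cl2, −78 °C; aq. potassium sodium tartrate; then CF3CO2H (cat.), THF/H2O, 0 °C
Reagents that add atoms: none
Why: Reductive transposition of a β-siloxy enoate (Stork–Danheiser type), in which the aluminium hydride reduces the ester in 1,2-fashion to the C14 allylic alcohol without touching the silyl enol ether and acid then ionises the C14–O bond with the help of the enol ether oxygen, loss of the silyl group giving the α-methylene ketone; no stereocentre is formed and, C6 being an alcohol already, C7 is not acidified and the exocyclic alkene should stay in place.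

Step 13
Reactants: 18 4-hydroxybenzoic acid
Product: 20 4-(tert-butyldimethylsilyloxy)benzoic acid, via silyl ester 19 (not isolated)
Conditions: tBuMe2SiCl (2.2 equiv), imidazole, DMF, rt; then AcOH/THF/H2O, rt
Reagents that add atoms: tert-butyldimethylsilyl chloride, CC(C)(C)[Si](C)(C)Cl
Why: Silylation of both acidic groups followed by selective hydrolysis of the labile silyl ester leaves the phenol protected as its silyl ether and the acid free for coupling.

Step 14
Reactants: 17 (1R,4R,5S,6S)-4,6-dihydroxydauc-8(14)-en-9-one; 20 4-(tert-butyldimethylsilyloxy)benzoic acid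
Product: 21 (1R,4R,5S,6S)-4-hydroxy-9-oxodauc-8(14)-en-6-yl 4-(tert-butyldimethylsilyloxy)benzoate
Conditions: DCC, DMAP (cat.), CH2Cl2, 0 °C → rt
Reagents that add atoms: none
Why: Steglich esterification acylates the only secondary hydroxyl (C6) with retention, the tertiary C4 hydroxyl being too hindered to react, so no selection between C6 and C9 oxygens is ever required.

Step 15
Reactants: 21 (1R,4R,5S,6S)-4-hydroxy-9-oxodauc-8(14)-en-6-yl 4-(tert-butyldimethylsilyloxy)benzoate
Product: 22 (1R,4R,5S,6S,9S)-4,9-dihydroxydauc-8(14)-en-6-yl 4-(tert-butyldimethylsilyloxy)benzoate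
Conditions: (R)-2-methyl-CBS-oxazaborolidine (0.3 equiv), catecholborane, toluene, −78 °C
Reagents that add atoms: none
Why: Corey–Bakshi–Shibata reduction, 1,2-selective for enones, in which the (R)-oxazaborolidine binds the C9 carbonyl anti to the α-branched sp2 carbon C8 (the large group) and delivers hydride to the β-face, giving the (9S)-alcohol with the hydroxyl α (cis to the C6 ester, trans to the C1 methyl), reagent control being relied on to override the modest bias of the ring.

Step 16
Reactants: 22 (1R,4R,5S,6S,9S)-4,9-dihydroxydauc-8(14)-en-6-yl 4-(tert-butyldimethylsilyloxy)benzoate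
Product: 23 ferugin
Conditions: Bu4NF, AcOH, THF, 0 °C
Reagents that add atoms: none
Why: Fluoride cleavage of the aryl silyl ether, buffered with acetic acid so that the phenoxide does not attack the ester, frees the phenol and gives ferugin with all five stereocentres as set.

Compound list
1 | (S)-terpinen-4-ol, (1S)-4-methyl-1-(propan-2-yl)cyclohex-3-en-1-ol | CC1=CC[C@](O)(C(C)C)CC1 | starting material
2 | trimethyl{[(1S)-4-methyl-1-(propan-2-yl)cyclohex-3-en-1-yl]oxy}silane | CC1=CC[C@](O[Si](C)(C)C)(C(C)C)CC1 | intermediate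
3 | (3S)-6-oxo-3-(propan-2-yl)-3-(trimethylsilyloxy)heptanal | O=CC[C@](O[Si](C)(C)C)(C(C)C)CCC(C)=O | intermediate
4 | (5R)-2-methyl-5-(propan-2-yl)-5-(trimethylsilyloxy)cyclopent-1-ene-1-carbaldehyde | O=CC1=C(C)CC[C@@]1(O[Si](C)(C)C)C(C)C | intermediate
5 | methylmagnesium bromide | C[Mg]Br | starting material
6 | 1-[(5R)-2-methyl-5-(propan-2-yl)-5-(trimethylsilyloxy)cyclopent-1-en-1-yl]ethan-1-ol, both carbinol epimers | CC(O)C1=C(C)CC[C@@]1(O[Si](C)(C)C)C(C)C | intermediate
7 | 1-[(5R)-2-methyl-5-(propan-2-yl)-5-(trimethylsilyloxy)cyclopent-1-en-1-yl]ethan-1-one | CC(=O)C1=C(C)CC[C@@]1(O[Si](C)(C)C)C(C)C | intermediate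
8 | fragment 1, triethyl({1-[(5R)-2-methyl-5-(propan-2-yl)-5-(trimethylsilyloxy)cyclopent-1-en-1-yl]ethenyl}oxy)silane | C=C(O[Si](CC)(CC)CC)C1=C(C)CC[C@@]1(O[Si](C)(C)C)C(C)C | intermediate
9 | methyl acetoacetate | COC(=O)CC(C)=O | starting material
10 | methyl 2-diazo-3-oxobutanoate | COC(=O)C(=[N+]=[N-])C(C)=O | intermediate
11 | fragment 2, methyl 3-(tert-butyldimethylsilyloxy)-2-diazobut-3-enoate | COC(=O)C(=[N+]=[N-])C(=C)O[Si](C)(C)C(C)(C)C | intermediate
12 | methyl (1S,2R)-1-[1-(tert-butyldimethylsilyloxy)ethenyl]-2-[(5R)-2-methyl-5-(propan-2-yl)-5-(trimethylsilyloxy)cyclopent-1-en-1-yl]-2-(triethylsilyloxy)cyclopropane-1-carboxylate, the two vinyl groups cis | COC(=O)[C@]1(C(=C)O[Si](C)(C)C(C)(C)C)C[C@@]1(O[Si](CC)(CC)CC)C2=C(C)CC[C@@]2(O[Si](C)(C)C)C(C)C | intermediate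
13 | methyl (1R,4R)-9-(tert-butyldimethylsilyloxy)-6-(triethylsilyloxy)-4-(trimethylsilyloxy)dauca-5,8-dien-14-oate | COC(=O)C1=C(O[Si](C)(C)C(C)(C)C)C[C@@]2(C)CC[C@@](O[Si](C)(C)C)(C(C)C)C2=C(O[Si](CC)(CC)CC)C1 | intermediate
14 | methyl (1R,4R,5R)-9-(tert-butyldimethylsilyloxy)-4-hydroxy-6-oxodauc-8-en-14-oate, trans-fused with H5 α | COC(=O)C1=C(O[Si](C)(C)C(C)(C)C)C[C@@]2(C)CC[C@@](O)(C(C)C)[C@@H]2C(=O)C1 | intermediate
15 | methyl (1R,4R,5S,6S)-9-(tert-butyldimethylsilyloxy)-4,6-dihydroxydauc-8-en-14-oate, 6α-OH | COC(=O)C1=C(O[Si](C)(C)C(C)(C)C)C[C@@]2(C)CC[C@@](O)(C(C)C)[C@@H]2[C@@H](O)C1 | intermediate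
16 | (1R,4R,5S,6S)-9-(tert-butyldimethylsilyloxy)dauc-8-ene-4,6,14-triol | OCC1=C(O[Si](C)(C)C(C)(C)C)C[C@@]2(C)CC[C@@](O)(C(C)C)[C@@H]2[C@@H](O)C1 | intermediate
17 | (1R,4R,5S,6S)-4,6-dihydroxydauc-8(14)-en-9-one | C=C1C[C@H](O)[C@@H]2[C@](C)(CC[C@@]2(O)C(C)C)CC1=O | intermediate
18 | 4-hydroxybenzoic acid | O=C(O)c1ccc(O)cc1 | starting material
19 | tert-butyldimethylsilyl 4-(tert-butyldimethylsilyloxy)benzoate | CC(C)(C)[Si](C)(C)OC(=O)c1ccc(O[Si](C)(C)C(C)(C)C)cc1 | intermediate
20 | 4-(tert-butyldimethylsilyloxy)benzoic acid | CC(C)(C)[Si](C)(C)Oc1ccc(cc1)C(=O)O | intermediate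
21 | (1R,4R,5S,6S)-4-hydroxy-9-oxodauc-8(14)-en-6-yl 4-(tert-butyldimethylsilyloxy)benzoate | C=C1C[C@H](OC(=O)c2ccc(O[Si](C)(C)C(C)(C)C)cc2)[C@@H]2[C@](C)(CC[C@@]2(O)C(C)C)CC1=O | intermediate
22 | (1R,4R,5S,6S,9S)-4,9-dihydroxydauc-8(14)-en-6-yl 4-(tert-butyldimethylsilyloxy)benzoate | C=C1C[C@H](OC(=O)c2ccc(O[Si](C)(C)C(C)(C)C)cc2)[C@@H]2[C@](C)(CC[C@@]2(O)C(C)C)C[C@@H]1O | intermediate
23 | ferugin, (1R,4R,5S,6S,9S)-4,9-dihydroxydauc-8(14)-en-6-yl 4-hydroxybenzoate | C=C1C[C@H](OC(=O)c2ccc(O)cc2)[C@@H]2[C@](C)(CC[C@@]2(O)C(C)C)C[C@@H]1O | target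

Total step count: 16 (steps 7, 8 and 13 are side branches).
Longest linear sequence: 13 steps (steps 1–6, 9–12, 14–16).

Steps most likely to fail

Step 9. The [3,3] shift at the fully substituted C1 terminus may be slower than heterolytic opening of the siloxy/ester-substituted cyclopropane bond. Stereochemical information would then be lost, or a vinylcyclopropane-to-cyclopentene drift would take over. Fallback: an ionic union without any pericyclic step, setting out from 8 and coming back at 14. Bromination of 8 with N-bromosuccinimide (THF, 0 °C) gives the bromomethyl ketone F1. Mukaiyama–Michael addition of 1-methoxy-1,3-bis(trimethylsilyloxy)buta-1,3-diene to the enone (TiCl4, CH2Cl2, −78 °C) forms C10–C1 and gives the bromo keto ester F2. K2CO3 in acetone under dilution closes C7–C8 by intramolecular C-alkylation of the β-keto ester, and acidic work-up frees the C4 hydroxyl to give the diketo ester F3. Selective O-silylation of its β-keto ester (tBuMe2SiCl, imidazole, DMF) returns to 14. In this fallback the C1 configuration would rest on the C4 centre alone.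

Step 12. The aluminium hydride may over-reduce or reduce in 1,4-fashion. During the acid stage the allyl cation may be captured by the C6 hydroxyl, or the exocyclic alkene may migrate into the ring. Fallback: introduce C14 by decarboxylative Mannich methylenation instead of by reduction, setting out from 15 and coming back at 17. Bu4NF/AcOH (THF, 0 °C) frees the β-keto ester F4, and LiOH (THF/H2O, 0 °C) saponifies it to the β-keto acid F5. Aqueous formaldehyde with diethylamine then gives 17 with loss of CO2. C14 then stems from formaldehyde and the original ester carbon is lost.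

Step 15. Facial selectivity at C9 may be poor if the ring bias opposes the catalyst, since the axial C1 methyl hinders hydride approach from the β-face. Fallback: substrate-controlled reduction followed by inversion, setting out from 21 and coming back at 23. NaBH4/CeCl3 in MeOH at −78 °C (Luche reduction) gives whichever C9 epimer the ring prefers. If that is 22, it is carried on as planned. If it is the 9β-alcohol F6, a Mitsunobu reaction (4-nitrobenzoic acid, PPh3, diisopropyl azodicarboxylate, THF) inverts C9 to the 9α-nitrobenzoate F7. K2CO3 in MeOH at 0 °C then removes the nitrobenzoate and the aryl silyl ether together to give 23, the hindered C6 ester being deactivated as its 4-oxidobenzoate.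

Further compounds
F1 | step 9 | 2-bromo-1-[(5R)-2-methyl-5-(propan-2-yl)-5-(trimethylsilyloxy)cyclopent-1-en-1-yl]ethan-1-one | BrCC(=O)C1=C(C)CC[C@@]1(O[Si](C)(C)C)C(C)C
F2 | step 9 | methyl 4-[2-(bromoacetyl)-1-methyl-3-(propan-2-yl)-3-(trimethylsilyloxy)cyclopentyl]-3-oxobutanoate, ring configuration as in 14 | BrCC(=O)[C@@H]1[C@](C)(CC[C@@]1(O[Si](C)(C)C)C(C)C)CC(=O)CC(=O)OC
F3 | step 9 | methyl (1R,4R,5R)-4-hydroxy-6,9-dioxodaucan-14-oate, C8 epimerisable | COC(=O)C1CC(=O)[C@@H]2[C@](C)(CC[C@@]2(O)C(C)C)CC1=O
F4 | step 12 | methyl (1R,4R,5S,6S)-4,6-dihydroxy-9-oxodaucan-14-oate, C8 epimerisable | COC(=O)C1C[C@H](O)[C@@H]2[C@](C)(CC[C@@]2(O)C(C)C)CC1=O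
F5 | step 12 | (1R,4R,5S,6S)-4,6-dihydroxy-9-oxodaucan-14-oic acid, C8 epimerisable | OC(=O)C1C[C@H](O)[C@@H]2[C@](C)(CC[C@@]2(O)C(C)C)CC1=O
F6 | step 15 | (1R,4R,5S,6S,9R)-4,9-dihydroxydauc-8(14)-en-6-yl 4-(tert-butyldimethylsilyloxy)benzoate, the 9β-epimer of 22 | C=C1C[C@H](OC(=O)c2ccc(O[Si](C)(C)C(C)(C)C)cc2)[C@@H]2[C@](C)(CC[C@@]2(O)C(C)C)C[C@H]1O
F7 | step 15 | (1R,4R,5S,6S,9S)-6-[4-(tert-butyldimethylsilyloxy)benzoyloxy]-4-hydroxydauc-8(14)-en-9-yl 4-nitrobenzoate | C=C1C[C@H](OC(=O)c2ccc(O[Si](C)(C)C(C)(C)C)cc2)[C@@H]2[C@](C)(CC[C@@]2(O)C(C)C)C[C@@H]1OC(=O)c3ccc(cc3)[N+](=O)[O-]
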